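**Plan**
- Retrosynthetic cuts, in order: the five O-protecting groups (four benzyl ethers and the chelated 5-O-methyl of unit 1); the C4–C4a bond of unit 1 (its ring C); the C3'(unit 1)–C8(unit 2) biaryl bond; the C2–O1 enol ether bond of unit 1; ring C of unit 2 through a 2'-hydroxychalcone.
- Enabling feature: ring A of unit 1 (oxygen at C5, methyl at C6, methoxy at C7, hydrogen at C8) is a 3,5-dimethoxy-4-methylphenoxy ring whose two ortho carbons are mirror images, so acylation at either one can give only the 6-methyl chromone.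
- Forward order: ring C of unit 2 closes first (chalcone to 8-iodoflavone); the ring B alkynoate takes up the symmetric phenol by oxa-Michael addition; Suzuki coupling joins this enol ether to C8 of unit 2; ring C of unit 1 closes last by Friedel–Crafts acylation; a one-pot deprotection ends the route.
- Stereochemistry: the target has no stereocentre. The only stereo element on the way, the enol ether geometry, comes from anti addition (Z) and is erased by the ring closure.

Key step: step 13

Remark: flavone locants are used, with unit 1 the 5-hydroxy-7-methoxy-6-methylflavone half and unit 2 the apigenin half. The target SMILES carries no axial descriptor, so the biaryl axis is treated as configurationally undefined and no atroposelective step is planned.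

**Route**

Step 1
Reactants: 1 2',4',6'-trihydroxyacetophenone
Product: 2 1-[4,6-bis(benzyloxy)-2-hydroxyphenyl]ethanone
Conditions: BnBr (2.1 equiv), K2CO3 (2.2 equiv), DMF, 0 °C → rt
Reagents that add atoms: benzyl bromide, BrCc1ccccc1
Why: Williamson etherification: the 4-hydroxyl and one of the two equivalent ortho hydroxyls are alkylated, after which the last hydroxyl is held in a hydrogen bond to the acetyl oxygen and is too weakly nucleophilic to react under these mild conditions.

Step 2
Reactants: 2 1-[4,6-bis(benzyloxy)-2-hydroxyphenyl]ethanone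
Product: 3 1-[4,6-bis(benzyloxy)-2-hydroxy-3-iodophenyl]ethanone
Conditions: NIS (1.0 equiv), CF3CO2H (cat.), MeCN/CH2Cl2, 0 °C → rt, dark
Reagents that add atoms: N-iodosuccinimide, O=C1CCC(=O)N1I
Why: Electrophilic aromatic iodination: of the two free ring positions the one ortho to the free, chelated phenol (C3) is the usual site of halogenation in 2-hydroxy-4,6-dialkoxyacetophenones, and one equivalent of N-iodosuccinimide limits the reaction to mono-iodination; this carbon becomes C8 of unit 2.

Step 3
Reactants: 3 1-[4,6-bis(benzyloxy)-2-hydroxy-3-iodophenyl]ethanone; 4 4-benzyloxybenzaldehyde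
Product: 5 (E)-1-[4,6-bis(benzyloxy)-2-hydroxy-3-iodophenyl]-3-(4-benzyloxyphenyl)prop-2-en-1-one
Conditions: KOH (50% aq.), EtOH/THF, rt
Reagents that add atoms: none
Why: Claisen–Schmidt condensation: the methyl ketone enolate adds to the non-enolisable aldehyde and E1cB dehydration gives the conjugated, thermodynamically preferred E enone, the aryl iodide and benzyl ethers being inert to hydroxide.

Step 4
Reactants: 5 (E)-1-[4,6-bis(benzyloxy)-2-hydroxy-3-iodophenyl]-3-(4-benzyloxyphenyl)prop-2-en-1-one
Product: 7 5,7-bis(benzyloxy)-2-(4-benzyloxyphenyl)-8-iodochromen-4-one, via flavanone 6 (not isolated)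
Conditions: I2 (10 mol %), DMSO, 120 °C
Reagents that add atoms: none
Why: Iodine-catalysed oxidative cyclisation of a 2'-hydroxychalcone: 6-endo oxa-Michael closure gives flavanone 6, α-iodination and loss of HI introduce the C2–C3 double bond, and DMSO reoxidises HI so that iodine is needed only in catalytic amount and the medium stays nearly neutral for the benzyl ethers.

Step 5
Reactants: 8 3-bromo-4-hydroxybenzaldehyde
Product: 9 4-benzyloxy-3-bromobenzaldehyde
Conditions: BnBr, K2CO3, DMF, rt
Reagents that add atoms: benzyl bromide, BrCc1ccccc1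
Why: Williamson etherification of the only phenol, which masks the future 4'-hydroxyl of unit 1 as a benzyl ether stable to every later base and palladium step.

Step 6
Reactants: 9 4-benzyloxy-3-bromobenzaldehyde
Product: 10 1-benzyloxy-2-bromo-4-ethynylbenzene
Conditions: dimethyl (1-diazo-2-oxopropyl)phosphonate, K2CO3, MeOH/THF, 0 °C → rt
Reagents that add atoms: dimethyl (1-diazo-2-oxopropyl)phosphonate, CC(=O)C(=[N+]=[N-])P(=O)(OC)OC
Why: Seyferth–Gilbert homologation in its Ohira–Bestmann form: methanolysis of the reagent releases the diazomethylphosphonate anion, which adds to the non-enolisable aldehyde, and the resulting diazoalkene loses N2 with a 1,2-hydride shift to give the terminal alkyne under conditions that leave the aryl bromide alone.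

Step 7
Reactants: 10 1-benzyloxy-2-bromo-4-ethynylbenzene
Product: 12 methyl 3-(4-benzyloxy-3-bromophenyl)prop-2-ynoate, via lithium acetylide 11 (not isolated)
Conditions: LiN(iPr)2, THF, −78 °C; ClCO2Me, −78 → 0 °C
Reagents that add atoms: methyl chloroformate, COC(=O)Cl
Why: C-Acylation of a lithium acetylide with a chloroformate: the amide base removes the acetylenic proton without the bromine–lithium exchange that an alkyllithium would risk, and the acetylide is acylated once because the alkynoate is a poorer electrophile than the chloroformate at low temperature.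

Step 8
Reactants: 13 2,6-dimethoxytoluene
Product: 15 3,5-dimethoxy-4-methylphenol, via aryl pinacol boronate 14 (not isolated)
Conditions: [Ir(OMe)(cod)]2 (1.5 mol %), dtbpy, B2pin2 (1.0 equiv), THF, 80 °C; then 30% aq. H2O2, NaOH, 0 °C → rt
Reagents that add atoms: hydrogen peroxide, OO
Why: Iridium-catalysed C–H borylation followed by oxidation of the C–B bond: borylation is sterically controlled and the only ring hydrogen without an ortho substituent is the one para to the methyl group, so boronate 14 and hence the phenol are single, mirror-symmetric isomers.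

Step 9
Reactants: 12 methyl 3-(4-benzyloxy-3-bromophenyl)prop-2-ynoate; 15 3,5-dimethoxy-4-methylphenol
Product: 16 methyl (Z)-3-(4-benzyloxy-3-bromophenyl)-3-(3,5-dimethoxy-4-methylphenoxy)prop-2-enoate
Conditions: Cs2CO3 (0.5 equiv), DMF, 60 °C
Reagents that add atoms: none
Why: Oxa-Michael addition of a phenoxide to an alkynoate: the oxygen adds at the aryl-bearing β-carbon and anti protonation places the aryloxy group cis to the ester (Z), although either geometry would serve because the alkene can equilibrate before ring closure in step 13.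

Step 10
Reactants: 16 methyl (Z)-3-(4-benzyloxy-3-bromophenyl)-3-(3,5-dimethoxy-4-methylphenoxy)prop-2-enoate
Product: 17 methyl (Z)-3-[4-benzyloxy-3-(4,4,5,5-tetramethyl-1,3,2-dioxaborolan-2-yl)phenyl]-3-(3,5-dimethoxy-4-methylphenoxy)prop-2-enoate
Conditions: B2pin2, Pd(dppf)Cl2 (5 mol %), KOAc, 1,4-dioxane, 90 °C
Reagents that add atoms: bis(pinacolato)diboron, CC1(C)OB(OC1(C)C)B1OC(C)(C)C(C)(C)O1
Why: Miyaura borylation: oxidative addition of the aryl bromide to zerovalent palladium, acetate-assisted transmetalation with the diboron and reductive elimination give the aryl boronate, KOAc being too weak a base to trigger Suzuki homocoupling or to touch the enoate.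

Step 11
Reactants: 17 methyl (Z)-3-[4-benzyloxy-3-(4,4,5,5-tetramethyl-1,3,2-dioxaborolan-2-yl)phenyl]-3-(3,5-dimethoxy-4-methylphenoxy)prop-2-enoate; 7 5,7-bis(benzyloxy)-2-(4-benzyloxyphenyl)-8-iodochromen-4-one
Product: 18 methyl (Z)-3-{4-benzyloxy-3-[5,7-bis(benzyloxy)-2-(4-benzyloxyphenyl)-4-oxochromen-8-yl]phenyl}-3-(3,5-dimethoxy-4-methylphenoxy)prop-2-enoate
Conditions: Pd(OAc)2 (5 mol %), SPhos (10 mol %), K3PO4, toluene/H2O (10:1), 90 °C
Reagents that add atoms: none
Why: Suzuki–Miyaura cross-coupling: the aryl iodide adds readily to zerovalent palladium and the bulky, electron-rich biaryl phosphine promotes transmetalation and reductive elimination at the tri-ortho-substituted axis, as in known couplings of 8-iodoflavones with ortho-alkoxyaryl boron reagents, while the biphasic phosphate base spares the methyl ester.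

Step 12
Reactants: 18 methyl (Z)-3-{4-benzyloxy-3-[5,7-bis(benzyloxy)-2-(4-benzyloxyphenyl)-4-oxochromen-8-yl]phenyl}-3-(3,5-dimethoxy-4-methylphenoxy)prop-2-enoate
Product: 19 (Z)-3-{4-benzyloxy-3-[5,7-bis(benzyloxy)-2-(4-benzyloxyphenyl)-4-oxochromen-8-yl]phenyl}-3-(3,5-dimethoxy-4-methylphenoxy)prop-2-enoic acid
Conditions: LiOH·H2O (5 equiv), THF/MeOH/H2O, 40 °C; then 1 M HCl to pH 3
Reagents that add atoms: lithium hydroxide, [Li+].[OH-]
Why: Ester saponification (acyl–oxygen cleavage by hydroxide): the vinylogous carbonate is attacked at the ester carbonyl rather than at the electron-rich β-carbon, and the flavone and aryl benzyl ethers tolerate LiOH at this temperature, so that mild acidification delivers the free acid.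

Step 13
Reactants: 19 (Z)-3-{4-benzyloxy-3-[5,7-bis(benzyloxy)-2-(4-benzyloxyphenyl)-4-oxochromen-8-yl]phenyl}-3-(3,5-dimethoxy-4-methylphenoxy)prop-2-enoic acid
Product: 21 8-[2-benzyloxy-5-(5,7-dimethoxy-6-methyl-4-oxochromen-2-yl)phenyl]-5,7-bis(benzyloxy)-2-(4-benzyloxyphenyl)chromen-4-one, via mixed trifluoroacetic anhydride 20 (not isolated)
Conditions: (CF3CO)2O (3 equiv), CH2Cl2, 0 °C → rt
Reagents that add atoms: none
Why: Trifluoroacetic anhydride turns acid 19 into mixed anhydride 20, whose ionisation gives an acylium ion that is stabilised by the β-aryloxy oxygen yet still electrophilic enough for the phloroglucinol-type phenoxy ring, which attacks through the carbon ortho to the ether oxygen (also ortho to one methoxy and para to the other) and rearomatises by proton loss, forming C4–C4a of unit 1. The closest known reaction is the Ruhemann-type flavone synthesis, the intramolecular Friedel–Crafts acylation of β-aryloxycinnamic acids, here run under the mild anhydride activation used to close xanthones from electron-rich 2-aryloxybenzoic acids. The pyranone (ring C of unit 1) closes in a six-membered mode, 6-exo-trig at the anhydride carbonyl (6-exo-dig if the free acylium ion reacts), by electrophilic aromatic substitution. No stereocentre is formed, and any E enol ether is funnelled into the same product because reversible C-protonation of the push–pull alkene by the liberated CF3CO2H lets the geometry equilibrate. The step needs site selectivity between the two ortho carbons of the phenoxy ring and chemoselectivity over the other arenes: the first is settled by the mirror symmetry of the 3,5-dimethoxy-4-methylphenoxy group, which makes both ortho carbons identical so that only the 6-methyl chromone with C8–H can arise, and the second by the fact that no other ring is comparably activated (ring B of unit 1 would have to close a strained indenone at a carbon meta to its ether oxygen, and ring A of unit 2 is deactivated by its own carbonyl). Anhydride activation at or below room temperature, with no added strong acid, is chosen so that the four benzyl ethers and the unit 2 flavone are left untouched.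

Step 14
Reactants: 21 8-[2-benzyloxy-5-(5,7-dimethoxy-6-methyl-4-oxochromen-2-yl)phenyl]-5,7-bis(benzyloxy)-2-(4-benzyloxyphenyl)chromen-4-one
Product: 22 8-[2-hydroxy-5-(5-hydroxy-7-methoxy-6-methyl-4-oxochromen-2-yl)phenyl]-5,7-dihydroxy-2-(4-hydroxyphenyl)chromen-4-one (CNP0113589.0)
Conditions: BCl3 (1 M in CH2Cl2, 12 equiv), C6HMe5 (12 equiv), CH2Cl2, −78 → 0 °C; MeOH, then aq. HCl
Reagents that add atoms: none
Why: Lewis acid ether cleavage: BCl3 ionises the aryl benzyl ethers and pentamethylbenzene traps the benzyl cations by Friedel–Crafts alkylation before they can C-benzylate the phloroglucinol rings, while chelation of boron between O5 and the C4 carbonyl of unit 1 activates only that methyl ether for attack by chloride and leaves the unchelated 7-O-methyl group in place.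

**Compound list**

1 | 2',4',6'-trihydroxyacetophenone | CC(=O)c1c(O)cc(O)cc1O | starting material
2 | 1-[4,6-bis(benzyloxy)-2-hydroxyphenyl]ethanone | CC(=O)c1c(O)cc(OCc2ccccc2)cc1OCc1ccccc1 | intermediate
3 | 1-[4,6-bis(benzyloxy)-2-hydroxy-3-iodophenyl]ethanone | CC(=O)c1c(O)c(I)c(OCc2ccccc2)cc1OCc1ccccc1 | intermediate
4 | 4-benzyloxybenzaldehyde | O=Cc1ccc(OCc2ccccc2)cc1 | starting material
5 | (E)-1-[4,6-bis(benzyloxy)-2-hydroxy-3-iodophenyl]-3-(4-benzyloxyphenyl)prop-2-en-1-one | O=C(/C=C/c1ccc(OCc2ccccc2)cc1)c1c(O)c(I)c(OCc2ccccc2)cc1OCc1ccccc1 | intermediate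
6 | (±)-5,7-bis(benzyloxy)-2-(4-benzyloxyphenyl)-8-iodochroman-4-one (flavanone, not isolated) | O=C1CC(c2ccc(OCc3ccccc3)cc2)Oc2c(I)c(OCc3ccccc3)cc(OCc3ccccc3)c21 | intermediate
7 | 5,7-bis(benzyloxy)-2-(4-benzyloxyphenyl)-8-iodochromen-4-one | O=c1cc(-c2ccc(OCc3ccccc3)cc2)oc2c(I)c(OCc3ccccc3)cc(OCc3ccccc3)c12 | intermediate
8 | 3-bromo-4-hydroxybenzaldehyde | O=Cc1ccc(O)c(Br)c1 | starting material
9 | 4-benzyloxy-3-bromobenzaldehyde | O=Cc1ccc(OCc2ccccc2)c(Br)c1 | intermediate
10 | 1-benzyloxy-2-bromo-4-ethynylbenzene | C#Cc1ccc(OCc2ccccc2)c(Br)c1 | intermediate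
11 | lithium (4-benzyloxy-3-bromophenyl)acetylide (not isolated) | [Li]C#Cc1ccc(OCc2ccccc2)c(Br)c1 | intermediate
12 | methyl 3-(4-benzyloxy-3-bromophenyl)prop-2-ynoate | COC(=O)C#Cc1ccc(OCc2ccccc2)c(Br)c1 | intermediate
13 | 2,6-dimethoxytoluene | COc1cccc(OC)c1C | starting material
14 | 2-(3,5-dimethoxy-4-methylphenyl)-4,4,5,5-tetramethyl-1,3,2-dioxaborolane (not isolated) | COc1cc(B2OC(C)(C)C(C)(C)O2)cc(OC)c1C | intermediate
15 | 3,5-dimethoxy-4-methylphenol | COc1cc(O)cc(OC)c1C | intermediate
16 | methyl (Z)-3-(4-benzyloxy-3-bromophenyl)-3-(3,5-dimethoxy-4-methylphenoxy)prop-2-enoate | COC(=O)/C=C(\Oc1cc(OC)c(C)c(OC)c1)c1ccc(OCc2ccccc2)c(Br)c1 | intermediate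
17 | methyl (Z)-3-[4-benzyloxy-3-(4,4,5,5-tetramethyl-1,3,2-dioxaborolan-2-yl)phenyl]-3-(3,5-dimethoxy-4-methylphenoxy)prop-2-enoate | COC(=O)/C=C(\Oc1cc(OC)c(C)c(OC)c1)c1ccc(OCc2ccccc2)c(B2OC(C)(C)C(C)(C)O2)c1 | intermediate
18 | methyl (Z)-3-{4-benzyloxy-3-[5,7-bis(benzyloxy)-2-(4-benzyloxyphenyl)-4-oxochromen-8-yl]phenyl}-3-(3,5-dimethoxy-4-methylphenoxy)prop-2-enoate | COC(=O)/C=C(\Oc1cc(OC)c(C)c(OC)c1)c1ccc(OCc2ccccc2)c(-c2c(OCc3ccccc3)cc(OCc3ccccc3)c3c(=O)cc(-c4ccc(OCc5ccccc5)cc4)oc23)c1 | intermediate
19 | (Z)-3-{4-benzyloxy-3-[5,7-bis(benzyloxy)-2-(4-benzyloxyphenyl)-4-oxochromen-8-yl]phenyl}-3-(3,5-dimethoxy-4-methylphenoxy)prop-2-enoic acid (precursor of the key step) | Cc1c(OC)cc(O/C(=C\C(=O)O)c2ccc(OCc3ccccc3)c(-c3c(OCc4ccccc4)cc(OCc4ccccc4)c4c(=O)cc(-c5ccc(OCc6ccccc6)cc5)oc34)c2)cc1OC | intermediate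
20 | mixed anhydride of acid 19 with trifluoroacetic acid (not isolated) | Cc1c(OC)cc(O/C(=C\C(=O)OC(=O)C(F)(F)F)c2ccc(OCc3ccccc3)c(-c3c(OCc4ccccc4)cc(OCc4ccccc4)c4c(=O)cc(-c5ccc(OCc6ccccc6)cc5)oc34)c2)cc1OC | intermediate
21 | 8-[2-benzyloxy-5-(5,7-dimethoxy-6-methyl-4-oxochromen-2-yl)phenyl]-5,7-bis(benzyloxy)-2-(4-benzyloxyphenyl)chromen-4-one (5(1)-O-methyl tetra-O-benzyl ether of the target) | COc1cc2oc(-c3ccc(OCc4ccccc4)c(-c4c(OCc5ccccc5)cc(OCc5ccccc5)c5c(=O)cc(-c6ccc(OCc7ccccc7)cc6)oc45)c3)cc(=O)c2c(OC)c1C | intermediate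
22 | 8-[2-hydroxy-5-(5-hydroxy-7-methoxy-6-methyl-4-oxochromen-2-yl)phenyl]-5,7-dihydroxy-2-(4-hydroxyphenyl)chromen-4-one (CNP0113589.0) | COc1cc2oc(-c3ccc(O)c(-c4c(O)cc(O)c5c(=O)cc(-c6ccc(O)cc6)oc45)c3)cc(=O)c2c(O)c1C | target

**Totals and risks**

Total step count: 14.
Longest linear sequence: 9 steps (steps 5, 6, 7, 9, 10, 11, 12, 13 and 14, from 8 to 22).

The three steps most likely to fail:

Step 11, the Suzuki coupling. Transmetalation is slow when a tri-ortho-substituted biaryl has to form, so protodeboronation of the elaborated boronate 17 and hydrodeiodination of 7 may outrun the coupling, and the hot aqueous base may begin to hydrolyse the enoate. The fallback joins ring B to unit 2 before the enol ether exists, so that a small and cheap boronate can be used in large excess.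
- Setting out from bromide 9, Miyaura borylation (B2pin2, Pd(dppf)Cl2, KOAc, dioxane) would give 4-benzyloxy-3-(4,4,5,5-tetramethyl-1,3,2-dioxaborolan-2-yl)benzaldehyde F1.
- Coupling of this boronate with iodide 7 (Pd(PPh3)4, K3PO4, DMF/H2O) should give 4-benzyloxy-3-[5,7-bis(benzyloxy)-2-(4-benzyloxyphenyl)-4-oxochromen-8-yl]benzaldehyde F2.
- Ohira–Bestmann homologation then gives 8-(2-benzyloxy-5-ethynylphenyl)-5,7-bis(benzyloxy)-2-(4-benzyloxyphenyl)chromen-4-one F3.
- Carboxylation with CO2 (AgI cat., Cs2CO3, DMF) gives the caesium 3-arylprop-2-ynoate F4 (not isolated), which MeI converts in the same flask into the methyl 3-arylprop-2-ynoate F5.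
- Oxa-Michael addition of phenol 15 (Cs2CO3, DMF) comes back to the route at ester 18.

Step 13, the Friedel–Crafts ring closure. The acylium ion is stabilised by the enol ether oxygen and may close slowly. During a long exposure to CF3CO2H the peri 5-O-benzyl group of unit 2 may be lost, or benzyl cations may migrate onto the electron-rich rings. The fallback closes ring C of unit 1 before the biaryl bond is made, on a small fragment that tolerates stronger activation.
- Setting out from bromo ester 16, saponification (LiOH) would give (Z)-3-(4-benzyloxy-3-bromophenyl)-3-(3,5-dimethoxy-4-methylphenoxy)prop-2-enoic acid F6.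
- Oxalyl chloride with catalytic DMF gives (Z)-3-(4-benzyloxy-3-bromophenyl)-3-(3,5-dimethoxy-4-methylphenoxy)prop-2-enoyl chloride F7 (not isolated).
- SnCl4 in CH2Cl2 at −20 °C cyclises it (Ruhemann flavone synthesis, with the same symmetry argument) to 2-(4-benzyloxy-3-bromophenyl)-5,7-dimethoxy-6-methylchromen-4-one F8.
- Miyaura borylation gives 2-[4-benzyloxy-3-(4,4,5,5-tetramethyl-1,3,2-dioxaborolan-2-yl)phenyl]-5,7-dimethoxy-6-methylchromen-4-one F9.
- Suzuki coupling of this boronate with iodide 7 (Pd(OAc)2, SPhos, K3PO4) comes back to the route at 21.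

Step 14, the global deprotection. Cleavage of the chelated 5-O-methyl ether of unit 1 may stay incomplete at the low temperature at which benzyl transfer is clean. Warming with excess BCl3 may begin to cleave the 7-O-methyl ether or allow C-benzylation of the phloroglucinol rings. The fallback separates the two events into orthogonal operations.
- Setting out from 21, hydrogenolysis (H2, Pd/C, THF/MeOH, rt) would remove the four benzyl groups and give 8-[5-(5,7-dimethoxy-6-methyl-4-oxochromen-2-yl)-2-hydroxyphenyl]-5,7-dihydroxy-2-(4-hydroxyphenyl)chromen-4-one F10.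
- Chelation-controlled demethylation (AlCl3, MeCN, 60 °C) then cleaves only the methyl ether peri to the C4 carbonyl and arrives at target 22.

**Further compounds**

F1 | step 11 | 4-benzyloxy-3-(4,4,5,5-tetramethyl-1,3,2-dioxaborolan-2-yl)benzaldehyde | O=Cc1ccc(OCc2ccccc2)c(B2OC(C)(C)C(C)(C)O2)c1
F2 | step 11 | 4-benzyloxy-3-[5,7-bis(benzyloxy)-2-(4-benzyloxyphenyl)-4-oxochromen-8-yl]benzaldehyde | O=Cc1ccc(OCc2ccccc2)c(-c2c(OCc3ccccc3)cc(OCc3ccccc3)c3c(=O)cc(-c4ccc(OCc5ccccc5)cc4)oc23)c1
F3 | step 11 | 8-(2-benzyloxy-5-ethynylphenyl)-5,7-bis(benzyloxy)-2-(4-benzyloxyphenyl)chromen-4-one | C#Cc1ccc(OCc2ccccc2)c(-c2c(OCc3ccccc3)cc(OCc3ccccc3)c3c(=O)cc(-c4ccc(OCc5ccccc5)cc4)oc23)c1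
F4 | step 11 | caesium 3-{4-benzyloxy-3-[5,7-bis(benzyloxy)-2-(4-benzyloxyphenyl)-4-oxochromen-8-yl]phenyl}prop-2-ynoate (not isolated) | [Cs+].[O-]C(=O)C#Cc1ccc(OCc2ccccc2)c(-c2c(OCc3ccccc3)cc(OCc3ccccc3)c3c(=O)cc(-c4ccc(OCc5ccccc5)cc4)oc23)c1
F5 | step 11 | methyl 3-{4-benzyloxy-3-[5,7-bis(benzyloxy)-2-(4-benzyloxyphenyl)-4-oxochromen-8-yl]phenyl}prop-2-ynoate | COC(=O)C#Cc1ccc(OCc2ccccc2)c(-c2c(OCc3ccccc3)cc(OCc3ccccc3)c3c(=O)cc(-c4ccc(OCc5ccccc5)cc4)oc23)c1
F6 | step 13 | (Z)-3-(4-benzyloxy-3-bromophenyl)-3-(3,5-dimethoxy-4-methylphenoxy)prop-2-enoic acid | OC(=O)/C=C(\Oc1cc(OC)c(C)c(OC)c1)c1ccc(OCc2ccccc2)c(Br)c1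
F7 | step 13 | (Z)-3-(4-benzyloxy-3-bromophenyl)-3-(3,5-dimethoxy-4-methylphenoxy)prop-2-enoyl chloride (not isolated) | ClC(=O)/C=C(\Oc1cc(OC)c(C)c(OC)c1)c1ccc(OCc2ccccc2)c(Br)c1
F8 | step 13 | 2-(4-benzyloxy-3-bromophenyl)-5,7-dimethoxy-6-methylchromen-4-one | COc1cc2oc(-c3ccc(OCc4ccccc4)c(Br)c3)cc(=O)c2c(OC)c1C
F9 | step 13 | 2-[4-benzyloxy-3-(4,4,5,5-tetramethyl-1,3,2-dioxaborolan-2-yl)phenyl]-5,7-dimethoxy-6-methylchromen-4-one | COc1cc2oc(-c3ccc(OCc4ccccc4)c(B4OC(C)(C)C(C)(C)O4)c3)cc(=O)c2c(OC)c1C
F10 | step 14 | 8-[5-(5,7-dimethoxy-6-methyl-4-oxochromen-2-yl)-2-hydroxyphenyl]-5,7-dihydroxy-2-(4-hydroxyphenyl)chromen-4-one | COc1cc2oc(-c3ccc(O)c(-c4c(O)cc(O)c5c(=O)cc(-c6ccc(O)cc6)oc45)c3)cc(=O)c2c(OC)c1C
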